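(All runs were generated by integration with made-up constants; noise was put on by code.)

Subtraction is the easy step: at 60.0 min the south-east flask shows 22.1% target and 2.0% substrate, so 75.9% of the substrate charged is missing from the readings.

| flask | substrate | partner | temperature | remark | time |
|---|---|---|---|---|---|
| south-east | 0.36 M | 0.432 M | 100 °C | the very flask that is asked about, followed so far |  |
| west | 0.36 M | 0.432 M | 106 °C | run made earlier |  |
| flask | 0.36 M | 0.432 M | 100 °C |  | 1.0 h |

- south-east (time / min: target / %, substrate / %): 5.00: 29.6, 49.3; 8.00: 32.9, 35.0; 12.0: 31.2, 23.6; 20.0: 27.1, 13.1; 40.0: 22.1, 4.2; 60.0: 22.1, 2.0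
- west (time / min: target / %, substrate / %): 5.00: 29.1, 37.3; 8.00: 28.8, 23.6; 12.0: 26.8, 15.0; 20.0: 25.2, 7.7; 40.0: 24.9, 2.5; 60.0: 25.1, 1.6

(each reading ± 0.3 percentage points)

- winter: change nothing and wait 30 min more
- noon: at 1.0 h add partner, 100% of the amount charged, then wait 30 min
- midnight: at 1.0 h raise the temperature by 20 K, then wait 30 min
- summer: at 1.0 h take out 90% of the target then present, then wait 30 min

- removed target is counted in
- the numbers in the tables scatter by 0.3 percentage points (one standard deviation)
- additions bring no volume worth counting

1. target, in percent of the substrate first charged, at 1.0 h
2. which option adds most target ("none" when 2 percentage points or less is all one gets) (winter / noon / midnight / summer / none)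
3. target present, with what was taken out counted in, in percent of the substrate first charged, after noon
4. target present, with what was taken out counted in, in percent of the substrate first charged, after midnight

Two chemists read that gap differently. The first calls the level stretch a stall: target stands at 22.1% and then 22.1% while substrate still falls from 4.2% to 2.0%, so she takes the missing material as dead and expects no option to pay more than 2 percentage points. The second points to the hotter west run, with the same charges, which levels off higher, at 25.1%, and holds that the level marks a balance, where the rate into target equals the rate out of it. Dividing one rate by the other removes time and leaves the return ratio ρ, the material standing in exchange with target per unit of target, which she reads as 3.43 by counting the whole gap as exchangeable. Her rule follows, with the temperature held and balance taken to return within the 30 min of waiting: if a share of target is taken out, the pool refills it, and the gain is that share times target times the fraction of the exchanging pair that stands as pool at balance, which I reckon at 15 points.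

The forecast takes the second side, reasoning that “the plateau is an equilibrium”. It gives 22.1% now, a gain of about 15.5 points by removal against my 15 points, so summer as the best option, 22.6% after noon and 32% after midnight.

The flask gives 21.7% now, 22.0% after noon and 37.7% after midnight, and the best option is midnight, adding 16 points against 13 points for summer. Summer and midnight each pay more than the stall view expected, yet that view keeps its ground where temperature and target stay untouched: winter adds −0.089 points and noon 0.34 points, both below 2 points.

    substrate ⇌ other conformer (K = 1.10, k = 0.0302 min⁻¹, Ea = 114 kJ mol⁻¹, ΔH = 27.0 kJ mol⁻¹)
    substrate + partner → target (k = 0.321 M⁻¹ min⁻¹, Ea = 65.0 kJ mol⁻¹)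
    partner + other conformer → isomer of the product A (k = 0.369 M⁻¹ min⁻¹, Ea = 60.0 kJ mol⁻¹)
    substrate + target → side product (k = 0.0706 M⁻¹ min⁻¹, Ea = 70.0 kJ mol⁻¹)
    target ⇌ isomer of the product B (K = 2.10, k = 0.0825 min⁻¹, Ea = 122 kJ mol⁻¹, ΔH = −62.0 kJ mol⁻¹)
    partner → decomposed reagent (k = 0.00436 min⁻¹, Ea = 116 kJ mol⁻¹)
    (constants at 100 °C)

The gap reading and the flask part over ρ: in the flask at 60.0 min, isomer of the product B over target is 2.04, less than the 3.43 read from the gap, and the same rule with this ratio gives 13 points for summer. On the neighbouring flask with [substrate] = 0.090 M, the gap reckoning gives 2.81, whereas isomer of the product B over target gives 2.08, from 54.4% of that isomer and 26.2% of target.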